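The easy step is to ask how fast Q can reach the solution, so I set the flask out first.

    Q ⇌ J, rate k1*(cs1 - [J]) while solid is left; crystals form when [J] > cs1 (cs1 = 2.3 mM, k1 = 7.94 × 10⁻⁵ s⁻¹)
    J + L → J.L (k2 = 0.0260 L mol⁻¹ s⁻¹)
    2 L → L2 (k3 = 8.59 × 10⁻⁵ L mol⁻¹ s⁻¹)
    J.L ⇌ E (K4 = 18, k4 = 2.16 × 10⁻⁴ s⁻¹)

Q 0.050 M; L 1.50 equiv (fed, over 10 h); time 15 d

- a doubled species enters its step squared and goes two at a time
- solid, in amounts per volume of the solution: Q
- at the start none of Q is in solution
- what has only dissolved of Q counts as not reacted
- the reaction counts as stopped when no species that holds the Q changes by six tenths of a point or more over the second half of the time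
- run time (flask): 15 d

- the state of affairs at 15 d: stopped, and by what, or still going (for what has run out or reacted, a solid counts together with what of it has only dissolved) (L has run out first / all of Q has reacted / forward and back rates have come level / it is still moving)
- part of the Q that has turned into other species by 15 d (what has only dissolved does not count)
- the J.L standing at 15 d, as a percentage of the Q charged
- the E standing at 15 d, as a percentage of the Q charged

With J held low, which I expect while L stands well above 3.05 mM, Q dissolves at its cap, the dissolution coefficient times the solubility: 1.83 × 10⁻⁷ M s⁻¹. The charge of L is 0.0750 M, and it is fed at 2.08 × 10⁻⁶ M s⁻¹, which is 11.4 times faster than the cap, so L piles up.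

Where does the piled-up L go? The L2 step loses L at twice its constant times L squared. I call the level of L at which this loss equals the cap the break-even level L*, the square root of the cap over twice that constant: 0.0326 M. The charge stands 2.30 times higher.

How does the comparison drift? Let s be the share of spent L that catches Q, the cap over the cap plus the L2 loss. As L falls, s climbs from 0.159 at the full charge through 0.5 at L* towards 1. I count the charge as if present at once and take the mean s above and below L*. That gives 0.0384 M of Q caught, or 76.8%. This is less than the Q charged, so I expect L to reach zero first.

J.L and E relax in 0.844 h, far shorter than the run, so they should stand at the balance 18: J.L 4.04% and E 72.8%.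

The forecast says L has run out first, with conversion 79.3% (76% to 82%), J.L 4.17% and E 75.1%, and adds that “solid Q remains”. Its conversion stands above mine.

The simulation gives L has run out first, with 0% of L and 21% of Q left, conversion 79.3%, J.L 4.17% and E 75.1%.

The Q stays unreacted because of the loss of L to L2: with that step struck out, conversion reaches 100%. In this flask L2 holds 47.1% of the L charged, against 48.8% by my reckoning. The neighbour flask with 0.380 equiv of L has a charge of 0.0190 M, below L*, so s runs from 0.746 up and the mean share predicts a conversion of 33.2%. That neighbour flask gives 34.9%.

All constants were set for the occasion.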